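All runs are calculated for an exercise; noise was put on by code.

The pitfall in these runs was to read the first pair of peaks and carry that ratio to the end of a flask.

| setting | ash | birch | alder | larch | dawn | autumn | noon |
|---|---|---|---|---|---|---|---|
| starting material | 0.50 M | 0.50 M | 0.50 M | 0.50 M | 0.50 M | 0.50 M | 0.50 M |
| coupling partner | 0.50 equiv | 0.25 equiv | 0.38 equiv | 0.50 equiv | 0.500 equiv (fed, over 2.5 min) | 0.500 equiv | 0.500 equiv |
| second substrate | 1 equiv | 1 equiv | 1 equiv | 0.50 equiv | 1.00 equiv | 1.00 equiv (fed, over 2.5 min) | 1.00 equiv |
| remark | run made earlier | run made earlier | run made earlier | run made earlier | all else is in the flask from the start; the feed brings no volume worth counting | all else is in the flask from the start; the feed brings no volume worth counting | everything together at the start |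
| time |  |  |  |  | 6.0 min | 6.0 min | 6.0 min |

- ash (time / min: target / %, cross product / %): 0.667: 5.2, 3.1; 1.33: 6.3, 5.3; 2.00: 6.3, 7.2; 3.00: 5.0, 8.9; 4.00: 5.4, 9.9
- birch (time / min: target / %, cross product / %): 0.417: 2.5, 3.3; 1.33: 2.8, 7.2; 2.00: 3.2, 8.3; 3.00: 2.5, 9.5; 5.00: 2.7, 12.2
- alder (time / min: target / %, cross product / %): 0.417: 3.0, 2.5; 1.33: 5.1, 5.6; 2.00: 4.7, 8.1; 3.00: 4.3, 8.8; 5.00: 3.8, 10.6
- larch (time / min: target / %, cross product / %): 0.417: 4.2, 1.7; 1.33: 8.5, 3.5; 2.00: 8.4, 2.8; 3.00: 8.3, 3.4; 5.00: 6.3, 4.6

(scatter of a reading: 0.5 percentage points)

* which flask leads in share of target in target plus cross product ("all alike" within 1.5 percentage points) (dawn / autumn / noon / all alike)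
* share of target in target plus cross product at the end, dawn
* share of target in target plus cross product at the end, autumn
* share of target in target plus cross product at the end, noon

In the table I divided target over cross product by charged coupling partner over charged second substrate. The first row of ash gave 3.35, but its last row gave 1.09, so the ratio fell with time. The last rows of birch, alder and larch gave 0.885, 0.943 and 1.37. Larch read highest, so I did not take the four for one constant, and I used their mean, 1.07, as a rough working figure. This is the late selectivity factor: target over cross product in a run's last row, per unit of charged partner over charged second substrate.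

The target in ash had stopped rising by 1.33 min, which lies inside the feed of 2.5 min, so I let the mean during the feed stand for the curve. A steady feed averages half its charge if consumption is ignored. Noon then gave a ratio of 0.536, a share of 34.9%. Dawn, with c(coupling partner) halved, gave 0.268, a share of 21.1%. Autumn, with c(second substrate) halved, gave 1.07, a share of 51.7%.

The forecast named autumn, with 18% for dawn, 52% for autumn and 30% for noon, arguing for autumn that “second substrate is scarce early”; my figures stood above it on dawn and noon.

The flasks gave 24.5% for dawn, 52.4% for autumn and 31.4% for noon.

    2 starting material → self-condensation product (k = 0.0140 M⁻¹ s⁻¹)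
    starting material + coupling partner → target (k = 0.0120 M⁻¹ s⁻¹)
    starting material + target → side product (k = 0.0170 M⁻¹ s⁻¹)
    coupling partner + target → over-reaction product (k = 0.0140 M⁻¹ s⁻¹)
    starting material + second substrate → cross product (k = 0.00290 M⁻¹ s⁻¹)
    second substrate + coupling partner → second product (k = 0.0300 M⁻¹ s⁻¹)

In autumn, starting material + coupling partner to target ran during the feed, and by 2.50 min target stood at 8.64% and cross product at 3.15%. By 6.00 min coupling partner was down to 2.22% of its charge, while cross product had reached 6.33% and target had fallen to 6.96%, a ratio of 1.10 against my 1.07 for autumn; per charged partner over charged second substrate that ratio is 2.20, not my 1.07. Over the first 2.50 min, mean c(coupling partner) in dawn was 0.700 of noon's, not the 0.5 I had assumed, and dawn's share came 3.4 percentage points above mine. For autumn's neighbour with 1.70 equiv of second substrate, 1.07 with the halved charge gives 38.7%, and that flask gave 36.1%.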